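**Plan**

- Retrosynthesis (target numbering: C1 quaternary carbinol carbon, C2 CH–OMe, C3=C4, C5 CH–OBz, C6 CH–OAc): the methyl ether, primary benzoate and acetate are removed, C3=C4 is traced back to a C3 formyl group and the C1/C6 cis-diol to a C1=C6 alkene. The ring is then cut at C2–C3 and C4–C5.
- Enabling feature: C2 and C5 both carry oxygen, are both allylic to C3=C4 and are cis across the six-membered ring, with the cis-diol at C1/C6 on the other face. This is the imprint of an (E,E)-1,4-dioxygenated diene C2=C1–C6=C5 adding to a two-carbon dienophile, the new C1=C6 bond being left for osmylation.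
- Forward: dihydroxyacetone acetonide is extended by two carbons to an ylidene acetaldehyde and enolised to a dienyl benzoate. A temporary 4H-1,3-dioxin ring (isopropylidene bridge between the C2 oxygen and the oxygen of the C1 hydroxymethyl group) locks the enol ether geometry. The carbocycle, the only ring of the target, is closed by an enantioselective Diels–Alder reaction with acrolein used as an acetylene equivalent.
- Then: dihydroxylation, acetylation, rhodium-catalysed loss of the formyl group (C3=C4 unveiled), acetonide removal, benzoylation of the primary hydroxyl and O-methylation at C2.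
- Stereochemistry: C2 and C5 (cis, and absolute) come from the suprafacial cycloaddition of the E,E-diene on the catalyst-shielded iminium ion; C1 and C6 come from osmylation anti to both allylic oxygens.

Key step: step 4

Remark (assumption): the catalyst antipode is assigned from the usual model for this catalyst class ((E)-iminium ion, benzyl group shielding one face, endo transition state, benzoyloxy-bearing diene terminus bonding to the iminium β-carbon), which points to the (5R)-imidazolidinone; if the sense of induction proved opposite, the (5S)-catalyst would be used with no other change.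

**Route**

Step 1
Reactants: 1 2,2-dimethyl-1,3-dioxan-5-one; 2 diethyl (cyanomethyl)phosphonate
Product: 4 2-(2,2-dimethyl-1,3-dioxan-5-ylidene)acetonitrile, via sodium phosphonate carbanion 3 (not isolated)
Conditions: NaH, THF, 0 °C; then 1, 0 °C to rt
Reagents that add atoms: none
Why: Horner–Wadsworth–Emmons olefination of an electrophilic α,α′-dialkoxy ketone by the stabilised phosphonate carbanion; the ketone is symmetrical, so the new double bond has no E/Z isomers and no stereocentre is formed.

Step 2
Reactants: 4 2-(2,2-dimethyl-1,3-dioxan-5-ylidene)acetonitrile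
Product: 6 2-(2,2-dimethyl-1,3-dioxan-5-ylidene)acetaldehyde, via N-aluminio aldimine 5 (not isolated)
Conditions: iBu2AlH (1.1 equiv), toluene, −78 °C; aq. potassium sodium tartrate, then pH 5 acetate buffer, 0 °C
Reagents that add atoms: water (O)
Why: Partial hydride reduction of the conjugated nitrile with a dialkylaluminium hydride stops at the N-aluminio aldimine, which buffered aqueous work-up hydrolyses to the enal without cleaving the 1,3-dioxane acetal; no stereocentre is formed.

Step 3
Reactants: 6 2-(2,2-dimethyl-1,3-dioxan-5-ylidene)acetaldehyde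
Product: 8 (E)-2-(2,2-dimethyl-4H-1,3-dioxin-5-yl)ethenyl benzoate, via potassium dienolate 7 (not isolated)
Conditions: KN(SiMe3)2, THF, −78 °C; then BzCl, −78 to 0 °C
Reagents that add atoms: benzoyl chloride (O=C(Cl)c1ccccc1)
Why: Vinylogous (γ) deprotonation of the enal and O-acylation of the extended potassium dienolate is the standard entry to 1-acyloxy-1,3-dienes; the enal reacts from its s-trans conformer, so the enol benzoate should form E, while the enol ether geometry at the other diene terminus is fixed by the dioxin ring (ring oxygen trans to the vinyl group), giving an E,E-type 1,4-dioxygenated diene.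

Step 4
Reactants: 8 (E)-2-(2,2-dimethyl-4H-1,3-dioxin-5-yl)ethenyl benzoate; 9 acrolein
Product: 12 (6R,8S,8aS)-8-formyl-2,2-dimethyl-6,7,8,8a-tetrahydro-4H-1,3-benzodioxin-6-yl benzoate, via acrolein iminium ion 10 (not isolated), via adduct iminium ion 11 (not isolated)
Conditions: (5R)-5-benzyl-2,2,3-trimethylimidazolidin-4-one hydrochloride (20 mol%), MeCN/H2O 95:5, −20 °C
Reagents that add atoms: none
Why: Condensation of 9 with the imidazolidinone salt gives the (E)-iminium ion 10, whose low-lying LUMO undergoes a concerted but asynchronous [4+2] cycloaddition with the s-cis diene unit of 8 to give iminium ion 11, and hydrolysis releases 12 and the catalyst; the closest known reaction type is the imidazolidinone-catalysed enantioselective Diels–Alder reaction of acrolein with 1-acyloxybuta-1,3-dienes. The one ring closed is the cyclohexene, formed as a six-membered ring by suprafacial [4πs+2πs] union of the diene termini (C8a and C6 of 12) with the two alkene carbons of acrolein (C8 and C7 of 12), which are the target bonds C2–C3 and C4–C5. Both oxygen substituents occupy the outside (E) positions of the diene, one of them held there by the dioxin ring, so the C8a–O1 and C6–O bonds must end up cis, and endo approach of the iminium carbon places the formyl group on C8 cis to both. The absolute configuration (6R,8aS) is controlled by the benzyl group of the (5R)-catalyst, which covers one face of the iminium alkene so that the diene adds endo to the open face. The step needs regioselectivity (formyl-bearing carbon bonded to C8a), endo selectivity and face selectivity: the alkoxy group at the dioxin terminus is a stronger donor than the benzoyloxy group, which makes the benzoyloxy-bearing terminus the nucleophilic one that bonds to the iminium β-carbon, and regioisomeric or exo adducts are distinct compounds that chromatography should remove. The formyl group is a helper only: it activates and orients the dienophile and is taken out in step 7, so that acrolein delivers the two carbons of an acetylene.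

Step 5
Reactants: 12 (6R,8S,8aS)-8-formyl-2,2-dimethyl-6,7,8,8a-tetrahydro-4H-1,3-benzodioxin-6-yl benzoate
Product: 13 (4aS,5S,6R,8S,8aS)-8-formyl-4a,5-dihydroxy-2,2-dimethylhexahydro-4H-1,3-benzodioxin-6-yl benzoate
Conditions: OsO4 (2 mol%), N-methylmorpholine N-oxide (1.5 equiv), acetone/H2O 4:1, 0 °C to rt
Reagents that add atoms: N-methylmorpholine N-oxide (C[N+]1([O-])CCOCC1); water (O)
Why: Catalytic osmylation (syn dihydroxylation with an N-oxide reoxidant) of the only alkene, the trisubstituted C4a=C5 bond, should occur on the face opposite to O1 at C8a, the benzoate at C6 and the formyl group at C8, which all lie on one face (empirical rule of osmylation anti to an allylic oxygen), and so sets the cis-diol at C4a and C5 trans to both allylic oxygens.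

Step 6
Reactants: 13 (4aS,5S,6R,8S,8aS)-8-formyl-4a,5-dihydroxy-2,2-dimethylhexahydro-4H-1,3-benzodioxin-6-yl benzoate
Product: 14 (4aR,5S,6R,8S,8aS)-5-acetoxy-8-formyl-4a-hydroxy-2,2-dimethylhexahydro-4H-1,3-benzodioxin-6-yl benzoate
Conditions: Ac2O, pyridine, 4-(dimethylamino)pyridine (5 mol%), CH2Cl2, 0 °C
Reagents that add atoms: acetic anhydride (CC(=O)OC(C)=O)
Why: Nucleophile-catalysed acylation distinguishes the secondary C5 hydroxyl from the tertiary C4a hydroxyl, which is inert under these conditions; no stereocentre is touched.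

Step 7
Reactants: 14 (4aR,5S,6R,8S,8aS)-5-acetoxy-8-formyl-4a-hydroxy-2,2-dimethylhexahydro-4H-1,3-benzodioxin-6-yl benzoate
Product: 15 (4aR,5S,6R,8aS)-5-acetoxy-4a-hydroxy-2,2-dimethyl-4a,5,6,8a-tetrahydro-4H-1,3-benzodioxin-6-yl benzoate
Conditions: [Rh(cod)(OMe)]2 (2.5 mol%), 4,5-bis(diphenylphosphino)-9,9-dimethylxanthene (5 mol%), 3-methoxybenzoic acid (5 mol%), norbornadiene (2 equiv), THF, 60 °C
Reagents that add atoms: none
Why: Rhodium-catalysed transfer hydroformylation run in the dehydroformylation direction: carboxylate-assisted activation of the formyl C–H bond, loss of CO to the C8 alkylrhodium and syn β-hydride elimination, with norbornadiene taking up H2 and CO; only C7 offers a β-hydrogen syn to the metal (H8a is anti because O1 is cis to the formyl group), so the double bond should form between C7 and C8 and the four remaining stereocentres are untouched.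

Step 8
Reactants: 15 (4aR,5S,6R,8aS)-5-acetoxy-4a-hydroxy-2,2-dimethyl-4a,5,6,8a-tetrahydro-4H-1,3-benzodioxin-6-yl benzoate
Product: 16 (1R,4S,5R,6S)-6-acetoxy-4,5-dihydroxy-5-(hydroxymethyl)cyclohex-2-en-1-yl benzoate
Conditions: AcOH/H2O 4:1, 40 °C
Reagents that add atoms: none
Why: Acid-catalysed hydrolysis of the isopropylidene acetal (cleavage at the acetal carbon, so the ring C–O bond and its configuration are kept) frees the allylic secondary and the primary hydroxyl; the esters are stable to aqueous acetic acid.

Step 9
Reactants: 16 (1R,4S,5R,6S)-6-acetoxy-4,5-dihydroxy-5-(hydroxymethyl)cyclohex-2-en-1-yl benzoate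
Product: 17 [(1R,2S,5R,6S)-6-acetoxy-5-(benzoyloxy)-1,2-dihydroxycyclohex-3-en-1-yl]methyl benzoate
Conditions: BzCl (1.05 equiv), 2,4,6-collidine, CH2Cl2, −40 to 0 °C
Reagents that add atoms: benzoyl chloride (O=C(Cl)c1ccccc1)
Why: Kinetically selective acylation of the primary hydroxyl with one equivalent of acid chloride and a hindered pyridine base at low temperature; the secondary allylic and the tertiary hydroxyl react much more slowly, and no stereocentre is touched.

Step 10
Reactants: 17 [(1R,2S,5R,6S)-6-acetoxy-5-(benzoyloxy)-1,2-dihydroxycyclohex-3-en-1-yl]methyl benzoate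
Product: 18 [(1R,2S,5R,6S)-6-acetoxy-5-(benzoyloxy)-1-hydroxy-2-methoxycyclohex-3-en-1-yl]methyl benzoate
Conditions: MeOTf, 2,6-di-tert-butyl-4-methylpyridine, CH2Cl2, 0 °C to rt
Reagents that add atoms: methyl trifluoromethanesulfonate (COS(=O)(=O)C(F)(F)F)
Why: O-Alkylation of the secondary allylic hydroxyl with a hard methylating agent and a hindered non-nucleophilic pyridine base, a non-basic Williamson-type etherification that leaves the three ester groups in place and avoids acyl migration; the tertiary hydroxyl is too hindered to compete, and since the C2–O bond is not broken the configuration is retained.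

**Compound list**

1 | 2,2-dimethyl-1,3-dioxan-5-one | CC1(C)OCC(=O)CO1 | starting material
2 | diethyl (cyanomethyl)phosphonate | CCOP(=O)(CC#N)OCC | starting material
3 | sodium cyano(diethoxyphosphoryl)methanide (carbanion of 2) | [Na+].CCOP(=O)([CH-]C#N)OCC | intermediate
4 | 2-(2,2-dimethyl-1,3-dioxan-5-ylidene)acetonitrile | N#CC=C1COC(C)(C)OC1 | intermediate
5 | (E)-N-(diisobutylalumanyl)-2-(2,2-dimethyl-1,3-dioxan-5-ylidene)ethan-1-imine | CC(C)C[Al](CC(C)C)/N=C/C=C1COC(C)(C)OC1 | intermediate
6 | 2-(2,2-dimethyl-1,3-dioxan-5-ylidene)acetaldehyde | O=CC=C1COC(C)(C)OC1 | intermediate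
7 | potassium (E)-2-(2,2-dimethyl-4H-1,3-dioxin-5-yl)ethen-1-olate | [K+].[O-]/C=C/C1=COC(C)(C)OC1 | intermediate
8 | (E)-2-(2,2-dimethyl-4H-1,3-dioxin-5-yl)ethenyl benzoate | O=C(O/C=C/C1=COC(C)(C)OC1)c1ccccc1 | intermediate
9 | acrolein (prop-2-enal) | C=CC=O | starting material
10 | (5R)-5-benzyl-2,2,3-trimethyl-4-oxo-1-[(E)-prop-2-en-1-ylidene]imidazolidin-1-ium chloride (iminium ion of 9 with the catalyst) | [Cl-].C=C/C=[N+]1\[C@H](Cc2ccccc2)C(=O)N(C)C1(C)C | intermediate
11 | (E)-iminium chloride of 12 with the (5R)-catalyst (C=N+ in place of the formyl C=O) | [Cl-].C(/[C@H]1C[C@@H](OC(=O)c2ccccc2)C=C2COC(C)(C)O[C@@H]12)=[N+]1/[C@H](Cc2ccccc2)C(=O)N(C)C1(C)C | intermediate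
12 | (6R,8S,8aS)-8-formyl-2,2-dimethyl-6,7,8,8a-tetrahydro-4H-1,3-benzodioxin-6-yl benzoate (O1 at C8a, the 6-benzoate and the 8-formyl group all cis; C4a=C5 double bond) | O=C[C@H]1C[C@@H](OC(=O)c2ccccc2)C=C2COC(C)(C)O[C@@H]12 | intermediate
13 | (4aS,5S,6R,8S,8aS)-8-formyl-4a,5-dihydroxy-2,2-dimethylhexahydro-4H-1,3-benzodioxin-6-yl benzoate (4a,5-cis-diol on the face opposite to O1, benzoate and formyl) | O=C[C@H]1C[C@@H](OC(=O)c2ccccc2)[C@H](O)[C@@]2(O)COC(C)(C)O[C@@H]12 | intermediate
14 | (4aR,5S,6R,8S,8aS)-5-acetoxy-8-formyl-4a-hydroxy-2,2-dimethylhexahydro-4H-1,3-benzodioxin-6-yl benzoate | O=C[C@H]1C[C@@H](OC(=O)c2ccccc2)[C@H](OC(C)=O)[C@@]2(O)COC(C)(C)O[C@@H]12 | intermediate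
15 | (4aR,5S,6R,8aS)-5-acetoxy-4a-hydroxy-2,2-dimethyl-4a,5,6,8a-tetrahydro-4H-1,3-benzodioxin-6-yl benzoate (C7=C8 double bond) | C1=C[C@@H](OC(=O)c2ccccc2)[C@H](OC(C)=O)[C@@]2(O)COC(C)(C)O[C@@H]12 | intermediate
16 | (1R,4S,5R,6S)-6-acetoxy-4,5-dihydroxy-5-(hydroxymethyl)cyclohex-2-en-1-yl benzoate | O[C@H]1C=C[C@@H](OC(=O)c2ccccc2)[C@H](OC(C)=O)[C@@]1(O)CO | intermediate
17 | [(1R,2S,5R,6S)-6-acetoxy-5-(benzoyloxy)-1,2-dihydroxycyclohex-3-en-1-yl]methyl benzoate | O[C@H]1C=C[C@@H](OC(=O)c2ccccc2)[C@H](OC(C)=O)[C@@]1(O)COC(=O)c1ccccc1 | intermediate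
18 | [(1R,2S,5R,6S)-6-acetoxy-5-(benzoyloxy)-1-hydroxy-2-methoxycyclohex-3-en-1-yl]methyl benzoate | CO[C@H]1C=C[C@@H](OC(=O)c2ccccc2)[C@H](OC(C)=O)[C@@]1(O)COC(=O)c1ccccc1 | target

**Step count and risks**

Total steps: 10. Longest linear sequence: 10 steps (1 to 18).

Steps most likely to fail:

Step 4. The processes at risk are acid-promoted hydrolysis of the enol acetal of 8 in the protic iminium medium and erosion of regio- or enantiocontrol. Fallback, from 8 back to 17: 8 and 9 are heated without catalyst (toluene, 80 °C, 2,6-di-tert-butyl-4-methylphenol as inhibitor), a thermal Diels–Alder reaction that should give the same ortho-endo adduct as a racemate, that is 12 together with the enantiomer of 12 F1. Steps 5 to 9 are then run on the racemate, which carries F1 through the enantiomer of 13 F2, the enantiomer of 14 F3, the enantiomer of 15 F4 and the enantiomer of 16 F5 to the enantiomer of 17 F6, obtained beside 17. The racemic allylic alcohol is resolved by lipase-catalysed transesterification (Burkholderia cepacia lipase, vinyl acetate, tert-butyl methyl ether, 30 °C). By the empirical size rule for secondary alcohols the (2R)-alcohol, whose larger carbinol substituent is the quaternary C1 and whose smaller one is the vinylic C3, should be acylated to the C2 acetate F7. Unchanged (2S)-alcohol 17 is separated by chromatography and enters step 10.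

Step 7. The processes at risk are β-alkoxide elimination of O1 from the C8 alkylrhodium intermediate, which would open the dioxane, and epimerisation at C8 followed by β-hydride elimination towards C8a to an enol ether. Fallback, from 14 back to 15: chlorite oxidation (NaClO2, NaH2PO4, 2-methylbut-2-ene, tBuOH/H2O; Pinnick oxidation) gives the carboxylic acid F8. Esterification with N-hydroxypyridine-2-thione (N,N′-dicyclohexylcarbodiimide, CH2Cl2, dark) gives the Barton ester F9. Visible-light irradiation of F9 with PhSeSePh (Barton decarboxylation with selenide trapping) gives the C8 phenyl selenide F10 (drawn trans to O1; either epimer serves). Oxidation with H2O2 and pyridine (CH2Cl2, 0 °C to rt) and selenoxide syn-elimination, which characteristically turns away from a β-carbon that carries oxygen, gives 15.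

Step 10. The processes at risk are slow alkylation of the hindered allylic hydroxyl and competing methylation of the tertiary hydroxyl. Fallback, from 15 to 18: with 10-camphorsulfonic acid in acetone (rt) the acetonide of 15 should migrate from the six-membered 1,3-dioxane to the more stable five-membered dioxolane on the tertiary and primary oxygens, giving the spiro-dioxolane F11, in which the C2 hydroxyl is the only free hydroxyl. Methylation as in step 10 gives the methyl ether F12. Aqueous acetic acid (40 °C) removes the acetonide to give the diol F13. Selective benzoylation of the primary hydroxyl as in step 9 gives 18.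

**Further compounds**

F1 | step 4 | enantiomer of 12 | O=C[C@@H]1C[C@H](OC(=O)c2ccccc2)C=C2COC(C)(C)O[C@H]12
F2 | step 4 | enantiomer of 13 | O=C[C@@H]1C[C@H](OC(=O)c2ccccc2)[C@@H](O)[C@]2(O)COC(C)(C)O[C@H]12
F3 | step 4 | enantiomer of 14 | O=C[C@@H]1C[C@H](OC(=O)c2ccccc2)[C@@H](OC(C)=O)[C@]2(O)COC(C)(C)O[C@H]12
F4 | step 4 | enantiomer of 15 | C1=C[C@H](OC(=O)c2ccccc2)[C@@H](OC(C)=O)[C@]2(O)COC(C)(C)O[C@H]12
F5 | step 4 | enantiomer of 16 | O[C@@H]1C=C[C@H](OC(=O)c2ccccc2)[C@@H](OC(C)=O)[C@]1(O)CO
F6 | step 4 | enantiomer of 17 | O[C@@H]1C=C[C@H](OC(=O)c2ccccc2)[C@@H](OC(C)=O)[C@]1(O)COC(=O)c1ccccc1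
F7 | step 4 | C2 acetate of the enantiomer of 17 | CC(=O)O[C@@H]1C=C[C@H](OC(=O)c2ccccc2)[C@@H](OC(C)=O)[C@]1(O)COC(=O)c1ccccc1
F8 | step 7 | carboxylic acid from 14 (8-carboxy in place of 8-formyl) | OC(=O)[C@H]1C[C@@H](OC(=O)c2ccccc2)[C@H](OC(C)=O)[C@@]2(O)COC(C)(C)O[C@@H]12
F9 | step 7 | Barton ester of F8 (2-thioxopyridin-1(2H)-yl ester) | O=C(ON1C=CC=CC1=S)[C@H]1C[C@@H](OC(=O)c2ccccc2)[C@H](OC(C)=O)[C@@]2(O)COC(C)(C)O[C@@H]12
F10 | step 7 | C8 phenyl selenide (phenylselanyl in place of the formyl group of 14, trans to O1) | c1ccccc1[Se][C@@H]1C[C@@H](OC(=O)c2ccccc2)[C@H](OC(C)=O)[C@@]2(O)COC(C)(C)O[C@@H]12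
F11 | step 10 | spiro-dioxolane isomer of 15 (acetonide on the tertiary C1 oxygen and the hydroxymethyl oxygen, C2 hydroxyl free) | O[C@H]1C=C[C@@H](OC(=O)c2ccccc2)[C@H](OC(C)=O)[C@@]12COC(C)(C)O2
F12 | step 10 | C2 methyl ether of F11 | CO[C@H]1C=C[C@@H](OC(=O)c2ccccc2)[C@H](OC(C)=O)[C@@]12COC(C)(C)O2
F13 | step 10 | (1R,4S,5R,6S)-6-acetoxy-5-hydroxy-5-(hydroxymethyl)-4-methoxycyclohex-2-en-1-yl benzoate | CO[C@H]1C=C[C@@H](OC(=O)c2ccccc2)[C@H](OC(C)=O)[C@@]1(O)CO
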